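**Plan**

1. Retrosynthetic cuts, in order: (i) C2–C3 of the flavanone C-ring by a carbene C–H insertion transform, which turns C2 into the CH2 of an aryl benzyl ether and C3 into a diazomethyl ketone carbon; (ii) the O1–C2 ether bond (Mitsunobu); (iii) the flavonol C3–O–aryl bond (SNAr on 4-fluorobenzaldehyde).
2. Enabling feature: in the flavanone, C2–H is benzylic and α to the ring oxygen O1, and C2 lies 1,6 to C3 across the rigid C4–C4a–C8a–O1 array. The atom 1,5 to C3 is O1, which bears no hydrogen, so a carbene at C3 can only reach this doubly activated C–H.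
3. Forward: kaempferol is capped at O7/O4', arylated at O3, benzylated at O5 and reduced to a benzylic alcohol; phloroacetophenone is bis-silylated; the halves are joined by Mitsunobu etherification; diazo transfer to the acetyl group; Rh(II)-catalysed C–H insertion closes the pyranone ring, the only ring made in the route, last; desilylation and hydrogenolysis finish.
4. Stereochemistry: C2 (S) is the only stereocentre. It is created in the key step by a homochiral dirhodium carboxylate that selects one of the two enantiotopic benzylic hydrogens; only buffered or neutral steps follow, so the base-labile flavanone centre never meets base.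
5. Protecting groups serve the key step: the flavanone A-ring oxygens carry TIPS groups (no activated C–H within reach of the carbene), and benzyl ethers sit only on the remote flavonol.

Key step: step 8

Remark: kaempferol (1) is taken as a purchased starting material; the sense of induction of the dirhodium catalyst at C2 is to be confirmed on a model benzyl ether, and the route is written for the ligand series that gives the 2S product.

**Route**

Step 1
Reactants: 1 kaempferol
Product: 2 7-(benzyloxy)-2-[4-(benzyloxy)phenyl]-3,5-dihydroxy-4H-chromen-4-one (7,4'-di-O-benzylkaempferol)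
Conditions: BnBr (2.1 equiv), K2CO3 (2.2 equiv), DMF, 0 °C to rt
Reagents that add atoms: benzyl bromide BrCc1ccccc1
Why: Williamson etherification in which the 7-OH and 4'-OH, the most acidic and least hindered phenols of kaempferol, react before the 3-OH and long before the chelated 5-OH, so about two equivalents of bromide at low temperature should stop at the 7,4'-diether.

Step 2
Reactants: 2 7,4'-di-O-benzylkaempferol; 3 4-fluorobenzaldehyde
Product: 4 4-({7-(benzyloxy)-2-[4-(benzyloxy)phenyl]-5-hydroxy-4-oxo-4H-chromen-3-yl}oxy)benzaldehyde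
Conditions: 3 (1.2 equiv), K2CO3 (1.5 equiv), DMF, 100 °C, argon
Reagents that add atoms: none
Why: SNAr (addition–elimination) of the flavonol 3-oxide on the para-formyl-activated fluoroarene, with the 5-OH held back by its hydrogen bond to C4=O and all other phenols capped; argon prevents oxidative cleavage of the flavonolate.

Step 3
Reactants: 4 the 5-hydroxy aldehyde
Product: 5 4-({5,7-bis(benzyloxy)-2-[4-(benzyloxy)phenyl]-4-oxo-4H-chromen-3-yl}oxy)benzaldehyde
Conditions: BnBr (1.5 equiv), K2CO3, cat. KI, DMF, 60 °C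
Reagents that add atoms: benzyl bromide BrCc1ccccc1
Why: Williamson etherification of the chelated 5-OH, which needs heat but meets no competing nucleophile, and the aldehyde has no α-hydrogen.

Step 4
Reactants: 5 the tri-O-benzyl aldehyde
Product: 6 5,7-bis(benzyloxy)-2-[4-(benzyloxy)phenyl]-3-[4-(hydroxymethyl)phenoxy]-4H-chromen-4-one
Conditions: NaBH4, THF/MeOH, 0 °C
Reagents that add atoms: none
Why: Borohydride reduction of the aryl aldehyde; the cross-conjugated γ-pyrone carbonyl of a flavone is not reduced by NaBH4 at 0 °C.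

Step 5
Reactants: 7 2',4',6'-trihydroxyacetophenone
Product: 8 1-{2-hydroxy-4,6-bis[(triisopropylsilyl)oxy]phenyl}ethan-1-one
Conditions: TIPSCl (2.2 equiv), imidazole, DMF, 0 °C to rt
Reagents that add atoms: triisopropylsilyl chloride CC(C)[Si](Cl)(C(C)C)C(C)C
Why: Silylation of the para OH and of one ortho OH; the last ortho OH is locked in a hydrogen bond to the acetyl C=O and resists the bulky chlorosilane, so the reaction should stop at the bis-ether.

Step 6
Reactants: 6 the benzylic alcohol; 8 the bis-TIPS hydroxyacetophenone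
Product: 9 1-{2-[(4-{[5,7-bis(benzyloxy)-2-(4-benzyloxyphenyl)-4-oxo-4H-chromen-3-yl]oxy}phenyl)methoxy]-4,6-bis[(triisopropylsilyl)oxy]phenyl}ethan-1-one
Conditions: PPh3, DIAD, THF, 0 °C to rt
Reagents that add atoms: none
Why: Mitsunobu etherification of a primary benzylic alcohol with the acidic chelated phenol under neutral conditions that spare the aryl silyl ethers; 6 has no free phenol to compete.

Step 7
Reactants: 9 the aryl methyl ketone
Product: 11 2-diazo-1-{2-[(4-{[5,7-bis(benzyloxy)-2-(4-benzyloxyphenyl)-4-oxo-4H-chromen-3-yl]oxy}phenyl)methoxy]-4,6-bis[(triisopropylsilyl)oxy]phenyl}ethan-1-one, via trifluoroacetyl diketone 10 (not isolated)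
Conditions: LiHMDS (1.1 equiv), THF, −78 °C, then CF3CO2CH2CF3; aq. NH4Cl work-up; crude 10 with MsN3, Et3N, H2O (1 equiv), MeCN, rt
Reagents that add atoms: methanesulfonyl azide CS(=O)(=O)N=[N+]=[N-] (the two diazo nitrogens of 11); 2,2,2-trifluoroethyl trifluoroacetate O=C(OCC(F)(F)F)C(F)(F)F (the CF3CO group of intermediate 10 only)
Why: Claisen C-trifluoroacetylation of the lithium enolate at the only enolisable position activates the α-carbon, and Regitz-type detrifluoroacetylative diazo transfer from the sulfonyl azide then installs N2 while the CF3CO group leaves on the sulfonamide nitrogen.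

Step 8
Reactants: 11 the aryl diazomethyl ketone
Product: 12 (2S)-2-(4-{[5,7-bis(benzyloxy)-2-(4-benzyloxyphenyl)-4-oxo-4H-chromen-3-yl]oxy}phenyl)-5,7-bis[(triisopropylsilyl)oxy]-2,3-dihydro-4H-chromen-4-one
Conditions: Rh2(PTTL)4 (1 mol %, enantiomer as required for the 2S configuration), CH2Cl2, slow addition of 11 by syringe pump (high dilution), rt, argon
Reagents that add atoms: none
Why: Loss of N2 from 11 at the dirhodium core gives an electrophilic rhodium carbene at the future C3, which takes up the hydridic benzylic C–H of the O1–CH2–aryl ether through a three-centre transition state and forms the C3–C2 bond as the metal leaves; the closest known reaction type is the rhodium(II)-carboxylate-catalysed intramolecular C–H insertion of 2-alkoxyaryl diazo ketones to chroman-4-ones, which has also been run with homochiral carboxylates. The pyranone ring closes by 1,6 insertion through a six-membered cyclic transition state, because the atom 1,5 to the carbene is O1 and carries no hydrogen and because C4, C4a, C8a and O1 hold the carbene and the CH2 group within reach of each other. C2 is the only new stereocentre and is set by the catalyst alone, the four N-phthaloyl-tert-leucinate ligands admitting only one of the two enantiotopic benzylic hydrogens to the carbene. The step needs chemoselectivity for C–H insertion over oxonium-ylide formation at O1 followed by [1,2]-benzyl shift to a 2-benzylbenzofuranone, and a rhodium carboxylate instead of copper, a non-coordinating solvent and the doubly activated C–H favour insertion. It also needs site selectivity among the ether groups, which is secured because the second ortho oxygen and the para oxygen carry TIPS groups with no activated C–H in reach and the three benzyl ethers sit on the remote flavonol. Slow addition at high dilution should keep carbene dimerisation and intermolecular reactions down.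

Step 9
Reactants: 12 the bis-TIPS flavanone
Product: 13 (2S)-2-(4-{[5,7-bis(benzyloxy)-2-(4-benzyloxyphenyl)-4-oxo-4H-chromen-3-yl]oxy}phenyl)-5,7-dihydroxy-2,3-dihydro-4H-chromen-4-one
Conditions: TBAF (2.5 equiv), AcOH (3 equiv), THF, 0 °C
Reagents that add atoms: none
Why: Fluoride cleaves the aryl Si–O bonds, and the acetic acid buffer keeps the phenols protonated so that the E1cB ring opening to the chalcone, the racemisation pathway of flavanones, should not occur.

Step 10
Reactants: 13 the tri-O-benzyl biflavonoid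
Product: 14 (2S)-2-(4-{[5,7-dihydroxy-2-(4-hydroxyphenyl)-4-oxo-4H-chromen-3-yl]oxy}phenyl)-5,7-dihydroxy-2,3-dihydro-4H-chromen-4-one (target)
Conditions: H2 (1 atm), 10% Pd/C, EtOAc/MeOH, rt, stopped at the calculated uptake
Reagents that add atoms: none
Why: Hydrogenolysis of the three aryl benzyl ethers under neutral conditions, which should leave the C2 configuration untouched; the cyclic secondary benzylic O1–C2 ether and the tetrasubstituted flavonol C2=C3 bond react much more slowly.

**Compound list**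

1 | kaempferol, 3,5,7-trihydroxy-2-(4-hydroxyphenyl)-4H-chromen-4-one | O=c1c(O)c(-c2ccc(O)cc2)oc2cc(O)cc(O)c12 | starting material
2 | 7-(benzyloxy)-2-[4-(benzyloxy)phenyl]-3,5-dihydroxy-4H-chromen-4-one | O=c1c(O)c(-c2ccc(OCc3ccccc3)cc2)oc2cc(OCc3ccccc3)cc(O)c12 | intermediate
3 | 4-fluorobenzaldehyde | O=Cc1ccc(F)cc1 | starting material
4 | 4-({7-(benzyloxy)-2-[4-(benzyloxy)phenyl]-5-hydroxy-4-oxo-4H-chromen-3-yl}oxy)benzaldehyde | O=Cc1ccc(Oc2c(-c3ccc(OCc4ccccc4)cc3)oc3cc(OCc4ccccc4)cc(O)c3c2=O)cc1 | intermediate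
5 | 4-({5,7-bis(benzyloxy)-2-[4-(benzyloxy)phenyl]-4-oxo-4H-chromen-3-yl}oxy)benzaldehyde | O=Cc1ccc(Oc2c(-c3ccc(OCc4ccccc4)cc3)oc3cc(OCc4ccccc4)cc(OCc4ccccc4)c3c2=O)cc1 | intermediate
6 | 5,7-bis(benzyloxy)-2-[4-(benzyloxy)phenyl]-3-[4-(hydroxymethyl)phenoxy]-4H-chromen-4-one | OCc1ccc(Oc2c(-c3ccc(OCc4ccccc4)cc3)oc3cc(OCc4ccccc4)cc(OCc4ccccc4)c3c2=O)cc1 | intermediate
7 | 2',4',6'-trihydroxyacetophenone, 1-(2,4,6-trihydroxyphenyl)ethan-1-one | CC(=O)c1c(O)cc(O)cc1O | starting material
8 | 1-{2-hydroxy-4,6-bis[(triisopropylsilyl)oxy]phenyl}ethan-1-one | CC(=O)c1c(O)cc(O[Si](C(C)C)(C(C)C)C(C)C)cc1O[Si](C(C)C)(C(C)C)C(C)C | intermediate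
9 | 1-{2-[(4-{[5,7-bis(benzyloxy)-2-(4-benzyloxyphenyl)-4-oxo-4H-chromen-3-yl]oxy}phenyl)methoxy]-4,6-bis[(triisopropylsilyl)oxy]phenyl}ethan-1-one | CC(=O)c1c(OCc2ccc(Oc3c(-c4ccc(OCc5ccccc5)cc4)oc4cc(OCc5ccccc5)cc(OCc5ccccc5)c4c3=O)cc2)cc(O[Si](C(C)C)(C(C)C)C(C)C)cc1O[Si](C(C)C)(C(C)C)C(C)C | intermediate
10 | 4,4,4-trifluoro-1-{2-[(4-{[5,7-bis(benzyloxy)-2-(4-benzyloxyphenyl)-4-oxo-4H-chromen-3-yl]oxy}phenyl)methoxy]-4,6-bis[(triisopropylsilyl)oxy]phenyl}butane-1,3-dione | O=C(CC(=O)C(F)(F)F)c1c(OCc2ccc(Oc3c(-c4ccc(OCc5ccccc5)cc4)oc4cc(OCc5ccccc5)cc(OCc5ccccc5)c4c3=O)cc2)cc(O[Si](C(C)C)(C(C)C)C(C)C)cc1O[Si](C(C)C)(C(C)C)C(C)C | intermediate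
11 | 2-diazo-1-{2-[(4-{[5,7-bis(benzyloxy)-2-(4-benzyloxyphenyl)-4-oxo-4H-chromen-3-yl]oxy}phenyl)methoxy]-4,6-bis[(triisopropylsilyl)oxy]phenyl}ethan-1-one | [N-]=[N+]=CC(=O)c1c(OCc2ccc(Oc3c(-c4ccc(OCc5ccccc5)cc4)oc4cc(OCc5ccccc5)cc(OCc5ccccc5)c4c3=O)cc2)cc(O[Si](C(C)C)(C(C)C)C(C)C)cc1O[Si](C(C)C)(C(C)C)C(C)C | intermediate
12 | (2S)-2-(4-{[5,7-bis(benzyloxy)-2-(4-benzyloxyphenyl)-4-oxo-4H-chromen-3-yl]oxy}phenyl)-5,7-bis[(triisopropylsilyl)oxy]-2,3-dihydro-4H-chromen-4-one | O=C1C[C@@H](c2ccc(Oc3c(-c4ccc(OCc5ccccc5)cc4)oc4cc(OCc5ccccc5)cc(OCc5ccccc5)c4c3=O)cc2)Oc2cc(O[Si](C(C)C)(C(C)C)C(C)C)cc(O[Si](C(C)C)(C(C)C)C(C)C)c21 | intermediate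
13 | (2S)-2-(4-{[5,7-bis(benzyloxy)-2-(4-benzyloxyphenyl)-4-oxo-4H-chromen-3-yl]oxy}phenyl)-5,7-dihydroxy-2,3-dihydro-4H-chromen-4-one | O=C1C[C@@H](c2ccc(Oc3c(-c4ccc(OCc5ccccc5)cc4)oc4cc(OCc5ccccc5)cc(OCc5ccccc5)c4c3=O)cc2)Oc2cc(O)cc(O)c21 | intermediate
14 | (2S)-2-(4-{[5,7-dihydroxy-2-(4-hydroxyphenyl)-4-oxo-4H-chromen-3-yl]oxy}phenyl)-5,7-dihydroxy-2,3-dihydro-4H-chromen-4-one | O=C1C[C@@H](c2ccc(Oc3c(-c4ccc(O)cc4)oc4cc(O)cc(O)c4c3=O)cc2)Oc2cc(O)cc(O)c21 | target

**Summary**

Total step count: 10. Longest linear sequence: 9 steps (steps 1–4 and 6–10, from kaempferol).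

Steps most likely to fail:

Step 8. The rhodium carbene may be captured by the lone pair of O1 (oxonium ylide, then [1,2]-benzyl shift) in place of inserting into the C–H bond, or the two enantiotopic hydrogens may be discriminated too weakly. The fallback sets out from 5 and 7 and comes back to the route at 14; it builds the C-ring the classical way round, with C2–C3 formed first as an alkene and O1–C2 last. Compound 7 would be dibenzylated (BnBr, K2CO3, DMF) to 1-[2,4-bis(benzyloxy)-6-hydroxyphenyl]ethan-1-one F1. Claisen–Schmidt condensation of this ketone with aldehyde 5 (KOH, EtOH/THF, rt) should give the (E)-2'-hydroxychalcone F2. Sodium acetate in refluxing ethanol should close it by intramolecular oxa-Michael addition to the racemic penta-O-benzyl flavanone F3. Hydrogenolysis (H2, Pd/C) should give the racemic biflavonoid F4, from which preparative HPLC on a polysaccharide chiral stationary phase should deliver 14.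

Step 7. The ortho triisopropylsilyl group may migrate from the aryl oxygen to the lithium enolate, or C-trifluoroacetylation of the doubly ortho-substituted ketone may stay incomplete. The fallback sets out from 9 and comes back at 11; it transfers the diazo group without any strong base. Heating 9 with N,N-dimethylformamide dimethyl acetal (toluene, 100 °C) should give the enaminone (E)-3-(dimethylamino)-1-{2-[(4-{[5,7-bis(benzyloxy)-2-(4-benzyloxyphenyl)-4-oxo-4H-chromen-3-yl]oxy}phenyl)methoxy]-4,6-bis[(triisopropylsilyl)oxy]phenyl}prop-2-en-1-one F5. Tosyl azide in MeCN at rt should then convert it into 11 by [3+2] cycloaddition and cycloreversion, with loss of the N-sulfonyl formamidine.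

Step 2. Addition of the hindered, chelated 3-oxide to the only moderately activated fluoroarene may be too slow at temperatures the flavonolate tolerates, so that arylation at O5 or decomposition takes over. The fallback sets out from 2 and comes back at 4. It is a copper-catalysed Ullmann-type C–O coupling of 2 with commercial 4-iodobenzaldehyde (CuI, picolinic acid, K3PO4, DMSO, 80 °C, argon). This replaces addition–elimination by oxidative addition and reductive elimination at copper and does not depend on activation of the arene; it makes no new compound (F0).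

Further compounds
F1 | step 8 | 1-[2,4-bis(benzyloxy)-6-hydroxyphenyl]ethan-1-one | CC(=O)c1c(O)cc(OCc2ccccc2)cc1OCc1ccccc1
F2 | step 8 | (E)-1-[2,4-bis(benzyloxy)-6-hydroxyphenyl]-3-[4-({5,7-bis(benzyloxy)-2-[4-(benzyloxy)phenyl]-4-oxo-4H-chromen-3-yl}oxy)phenyl]prop-2-en-1-one | O=C(/C=C/c1ccc(Oc2c(-c3ccc(OCc4ccccc4)cc3)oc3cc(OCc4ccccc4)cc(OCc4ccccc4)c3c2=O)cc1)c1c(O)cc(OCc2ccccc2)cc1OCc1ccccc1
F3 | step 8 | racemic 5,7-bis(benzyloxy)-2-(4-{[5,7-bis(benzyloxy)-2-(4-benzyloxyphenyl)-4-oxo-4H-chromen-3-yl]oxy}phenyl)-2,3-dihydro-4H-chromen-4-one | O=C1CC(c2ccc(Oc3c(-c4ccc(OCc5ccccc5)cc4)oc4cc(OCc5ccccc5)cc(OCc5ccccc5)c4c3=O)cc2)Oc2cc(OCc3ccccc3)cc(OCc3ccccc3)c21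
F4 | step 8 | racemic 2-(4-{[5,7-dihydroxy-2-(4-hydroxyphenyl)-4-oxo-4H-chromen-3-yl]oxy}phenyl)-5,7-dihydroxy-2,3-dihydro-4H-chromen-4-one | O=C1CC(c2ccc(Oc3c(-c4ccc(O)cc4)oc4cc(O)cc(O)c4c3=O)cc2)Oc2cc(O)cc(O)c21
F5 | step 7 | (E)-3-(dimethylamino)-1-{2-[(4-{[5,7-bis(benzyloxy)-2-(4-benzyloxyphenyl)-4-oxo-4H-chromen-3-yl]oxy}phenyl)methoxy]-4,6-bis[(triisopropylsilyl)oxy]phenyl}prop-2-en-1-one | CN(C)/C=C/C(=O)c1c(OCc2ccc(Oc3c(-c4ccc(OCc5ccccc5)cc4)oc4cc(OCc5ccccc5)cc(OCc5ccccc5)c4c3=O)cc2)cc(O[Si](C(C)C)(C(C)C)C(C)C)cc1O[Si](C(C)C)(C(C)C)C(C)C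
F0 | step 2 | none | none
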